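(The earlier runs and the new flask are simulated for an exercise.)

**Early curve.** At early times the monomer in chains climbs slowly, and later the free monomer falls by first-order decay, so I freeze the one thing that looks nearly constant late on: the number of growing chains, which makes the late slope of ln(1/(1−x)), with x the fraction of monomer in chains, a pseudo-first-order constant that counts them.

| setting | north-east | north-west | winter | dusk |
|---|---|---|---|---|
| free monomer | 0.30 M | 0.30 M | 0.30 M | 0.30 M |
| initiator | 3.5 mol% | 12 mol% | 5 mol% | 20 mol% |
| remark | run made earlier | run made earlier |  |  |
| time |  |  | 3.0 d | 3.0 d |

| run | time / d | monomer in chains / % |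
|---|---|---|
| north-east | 0.250 | 9.4 |
| north-east | 0.417 | 22.1 |
| north-east | 0.625 | 37.4 |
| north-east | 1.04 | 60.4 |
| north-east | 1.67 | 82.8 |
| north-east | 3.00 | 96.7 |
| north-west | 0.208 | 20.5 |
| north-west | 0.625 | 69.3 |
| north-west | 1.04 | 89.7 |
| north-west | 1.67 | 97.9 |
| north-west | 2.50 | 99.7 |
| north-west | 3.00 | 99.4 |

(standard deviation of a reading: 0.5 percentage points)

1. which of the two ends with the longer chains by the average number of monomer units in a chain (chains begun, living or dead) ("neither" if they lie within 10%) (winter / dusk / neither)
2. average number of monomer units in a chain (chains begun, living or dead) at the end, winter
3. average number of monomer units in a chain (chains begun, living or dead) at the end, dusk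

- the average divides the monomer in chains by the number of chains begun, living and dead together
- the numbers in the tables scatter by 0.5 percentage points (one standard deviation)
- the earlier runs do not show the number of chains; that part of a forecast is a guess

**Lower bound.** One chain per initiator at full conversion gives winter 20.0 and dusk 5.00. The hand can tighten this. The late slopes read 1.24 /d in north-east and 2.57 /d in north-west, so by these readings chains go as loading to the power 0.590. Taking one chain per initiator in north-east as the limit and scaling by that power defines the slope floor: winter 23.2, dusk 10.2.

**Upper bound.** North-east's first two readings extrapolate to a starting rate of 0.0894 /d, and its late line gives a lag of 0.252 d. If starting dies away over the lag, chains begun are their product, 2.25% of the monomer. I allow that rate to be lower by a factor 3, which gives estimated ceilings of winter 108 and dusk 47.7. My own central reckoning is winter 36.0 and dusk 15.9.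

**The forecast.** The forecast says winter, with 100 (range 20 to 600) and 26 (range 5 to 150), holding that “Chains begun scale with initiator”. Its winter value lies just below my ceiling, and its dusk value lies above my slope floor.

**The flask.** The longer chains are in winter, with winter 32.9 and dusk 16.7.

    free monomer + initiator → living end + monomer in chains (k = 0.260 /M/h)
    free monomer + living end → monomer in chains + living end, rate k2*[living end]*[free monomer] (k = 8.10 /M/h)
    2 initiator → spent initiator (k = 1.90 /M/h)
    2 free monomer → homo dimer (k = 9.50 × 10⁻⁴ /M/h)

**Length ratio.** Both lengths stand above the slope floor, winter 32.9 against 23.2 and dusk 16.7 against 10.2, and their ratio is 1.97, not the charge ratio 4.00. The difference in loading of initiator is the main reason that dusk ends shorter, and the loss of 2 initiator to spent initiator is a part of why the ratio stays below the charge ratio: the dusk run without that loss gives 11.1, not 16.7, and with it dusk keeps 4.9% of its charged initiator at 3.00 d. For the neighbour, winter's flask at 12 mol% of initiator, the slope floor is 13.8, and that flask gives 20.9.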